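**Retrosynthetic overview**

1. Endgame: both 3-methylbut-2-enoates are put on diol 16 at once; the epoxy ketone then comes from enone 17 by Luche reduction, hydroxyl-directed epoxidation (oxirane cis to the side chain) and oxidation.
2. The only carbocycle (ring A) is closed in one flask by a [3+3] union of but-2-en-2-ylmagnesium bromide 12 (C4) with the vinyl glycidic thioester 11 (C11). Acyl substitution makes the C(=O)–C(CH3) bond; the γ-methyl of the new enone, as its dienolate, then opens the oxirane and makes the ring CH2–CH bond.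
3. Enabling feature: in 13 the oxirane carbon that becomes the ring CH is allylic to the 1,1-disubstituted alkene (the later exocyclic methylene) and trans to the acyl carbon, and the ketone has no enolizable α′-hydrogen. Only six-membered γ-C-alkylation at that carbon is therefore possible, and it delivers the ring hydroxyl and the ring CH centre as the trans pair.
4. Fragment 11: acrolein → 2-bromoacrolein → Brown allylation (side-chain carbinol) → cross-metathesis (prenyl end) → Stille diene synthesis → Sharpless epoxidation (source of both ring centres) → acid → 2-pyridyl thioester.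
5. Order of ring formation: temporary oxirane of 9 (step 6, consumed in step 9) → ring A (step 9) → final oxirane (step 13).

Key step: step 9

Remark: 2-bromoacrolein is labile and is made fresh. Reagent 12 is sold as an E/Z mixture and is used as such, because both isomers should converge in step 9. Ring positions below follow the cyclohexenone numbering of 15 (C-1 carbonyl, C-2 methyl-bearing, C-5 side-chain-bearing, C-6 oxygen-bearing).

**Route**

Step 1
Reactants: 1 acrolein
Product: 3 2-bromoacrolein, via 2,3-dibromopropanal 2 (not isolated)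
Conditions: Br2, CH2Cl2, −78 °C; then Et3N, −78 → 0 °C
Reagents that add atoms: bromine, BrBr
Why: Bromination of the enal C=C followed by E1cB loss of HBr from the dibromo aldehyde (bromination–dehydrobromination); no stereocentre is formed.

Step 2
Reactants: 3 2-bromoacrolein
Product: 4 (3R)-2-bromohexa-1,5-dien-3-ol
Conditions: (+)-Ipc2B(allyl), Et2O, −78 °C; then NaOH, H2O2, 0 °C
Reagents that add atoms: (+)-B-allyldiisopinocampheylborane, C=CCB([C@H]1C[C@H]2C[C@@H]([C@@H]1C)C2(C)C)[C@H]1C[C@H]2C[C@@H]([C@@H]1C)C2(C)C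
Why: Brown asymmetric allylboration through a closed chair transition state; the (+)-reagent (the antipode that turns benzaldehyde into (R)-1-phenylbut-3-en-1-ol) should set the future side-chain carbinol as R.

Step 3
Reactants: 4 (3R)-2-bromohexa-1,5-dien-3-ol
Product: 5 (3R)-2-bromo-6-methylhepta-1,5-dien-3-ol
Conditions: RuCl2(=CHPh)(PCy3)(H2IMes) (second-generation Grubbs catalyst, cat.), 2-methyl-2-butene/CH2Cl2, rt
Reagents that add atoms: 2-methyl-2-butene, CC=C(C)C
Why: Olefin cross-metathesis of the monosubstituted alkene installs the prenyl terminus, and the 1,1-disubstituted bromoalkene should be inert to the ruthenium carbene.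

Step 4
Reactants: 5 (3R)-2-bromo-6-methylhepta-1,5-dien-3-ol
Product: 6 tert-butyl{[(3R)-2-bromo-6-methylhepta-1,5-dien-3-yl]oxy}dimethylsilane
Conditions: TBSCl, imidazole, DMF, rt
Reagents that add atoms: tert-butyldimethylsilyl chloride, CC(C)(C)[Si](C)(C)Cl
Why: Standard silylation; the ether shields the secondary allylic alcohol from the titanium epoxidation of step 6 and from the bases of step 9.

Step 5
Reactants: 6 silyl ether of 5; 7 (2E)-3-(tributylstannyl)prop-2-en-1-ol
Product: 8 (2E,5R)-5-[(tert-butyldimethylsilyl)oxy]-8-methyl-4-methylidenenona-2,7-dien-1-ol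
Conditions: Pd(PPh3)4 (cat.), CuI (cat.), DMF, 45 °C
Reagents that add atoms: none
Why: Stille cross-coupling of the 2-bromo-1-alkene with the E-vinylstannane proceeds with retention of alkene geometry and gives the 2-substituted 1,3-diene.

Step 6
Reactants: 8 dienol
Product: 9 [(2R,3R)-3-{(3R)-3-[(tert-butyldimethylsilyl)oxy]-6-methylhepta-1,5-dien-2-yl}oxiran-2-yl]methanol
Conditions: Ti(OiPr)4 (cat.), D-(−)-diethyl tartrate, t-BuOOH, 4 Å MS, CH2Cl2, −20 °C
Reagents that add atoms: tert-butyl hydroperoxide, CC(C)(C)OO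
Why: Sharpless asymmetric epoxidation touches only the C=C of the primary allylic alcohol, and the D-(−)-tartrate catalyst should deliver oxygen to the face that gives the (2R,3R)-oxirane.

Step 7
Reactants: 9 epoxy alcohol
Product: 10 (2S,3R)-3-{(3R)-3-[(tert-butyldimethylsilyl)oxy]-6-methylhepta-1,5-dien-2-yl}oxirane-2-carboxylic acid
Conditions: TEMPO (cat.), PhI(OAc)2, MeCN/pH 7 buffer, 0 °C → rt
Reagents that add atoms: water, O
Why: Oxoammonium oxidation of the primary alcohol to the aldehyde and of its hydrate to the acid leaves the stereocentres and the alkenes untouched (the descriptor at C-2 changes only by priority).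

Step 8
Reactants: 10 glycidic acid
Product: 11 S-(pyridin-2-yl) (2S,3R)-3-{(3R)-3-[(tert-butyldimethylsilyl)oxy]-6-methylhepta-1,5-dien-2-yl}oxirane-2-carbothioate
Conditions: 2,2'-dipyridyl disulfide, PPh3, CH2Cl2, 0 °C → rt
Reagents that add atoms: 2,2'-dipyridyl disulfide, c1ccc(SSc2ccccn2)nc1
Why: Mukaiyama redox condensation turns the acid into the chelating 2-pyridyl thioester under neutral conditions that spare the vinyl oxirane.

Step 9
Reactants: 11 2-pyridyl thioester; 12 but-2-en-2-ylmagnesium bromide (E/Z mixture)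
Product: 15 (5S,6S)-5-{(3R)-3-[(tert-butyldimethylsilyl)oxy]-6-methylhepta-1,5-dien-2-yl}-6-hydroxy-2-methylcyclohex-2-en-1-one, via epoxy dienone 13 (not isolated), via potassium dienolate 14 (not isolated)
Conditions: 12 (1.1 equiv), THF, −78 °C; then KOt-Bu (2.5 equiv), −78 → 0 °C; aq NH4Cl
Reagents that add atoms: none
Why: Proposed new method: the Grignard reagent acylates the chelating thioester to give epoxy dienone 13 (C-1–C-2 bond, Mukaiyama ketone synthesis); the γ-methyl carries the only acidic hydrogens, so KOt-Bu forms dienolate 14 reversibly, and its γ-carbon displaces the oxirane oxygen at the allylic carbon (C-4–C-5 bond); the closest known reaction types are intramolecular γ-alkylation of ketone dienolates, the Stork epoxynitrile cyclization and the oxy-anion-accelerated 6π closure of 2-oxidohexatrienes. Ring A closes in a 6-(enolendo)-exo-tet mode that is endo with respect to the oxirane (attack at its distal, allylic carbon). C-5 is set by SN2 inversion at the Sharpless-derived oxirane carbon and C-6 keeps its configuration, which should give the trans-5,6 pair directly. The step needs γ- over α-alkylation and attack at the allylic oxirane carbon rather than at the proximal carbon or the vinyl terminus: α-attack could only form a three- or four-membered ring, closure on the proximal carbon is a disfavoured 5-(enolendo) process, and the trans-oxirane holds the vinyl group anti to the acyl tether so that a six-membered SN2′ transition state cannot be reached. Because γ-deprotonation and α-reprotonation are reversible, both alkene isomers of 13 and both enolate geometries should drain through the one dienolate that can cyclize.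

Step 10
Reactants: 15 hydroxy enone
Product: 16 (5S,6S)-6-hydroxy-5-[(3R)-3-hydroxy-6-methylhepta-1,5-dien-2-yl]-2-methylcyclohex-2-en-1-one
Conditions: HF·pyridine, pyridine/THF, 0 °C → rt
Reagents that add atoms: none
Why: Buffered fluoride desilylation frees the side-chain carbinol without exposing the α′-hydroxy enone to strong base.

Step 11
Reactants: 16 diol
Product: 17 (3R)-6-methyl-2-[(1S,6S)-4-methyl-6-(3-methylbut-2-enoyloxy)-5-oxocyclohex-3-en-1-yl]hepta-1,5-dien-3-yl 3-methylbut-2-enoate
Conditions: 3-methylbut-2-enoyl chloride (3 equiv), pyridine, DMAP (cat.), CH2Cl2, 0 °C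
Reagents that add atoms: 3-methylbut-2-enoyl chloride, CC(C)=CC(=O)Cl
Why: DMAP-catalysed acylation of both secondary alcohols with retention; pyridine at 0 °C is chosen to limit deconjugation of the acyl chloride through its vinylketene.

Step 12
Reactants: 17 enone diester
Product: 18 allylic alcohol (17 with the ring C=O reduced to CH–OH; hydroxyl cis to the side chain and trans to the neighbouring acyloxy group)
Conditions: NaBH4, CeCl3·7H2O, MeOH, −78 °C
Reagents that add atoms: none
Why: Luche 1,2-reduction; axial hydride delivery to the half-chair with both ring substituents pseudo-equatorial should give the pseudo-equatorial alcohol, as in carvone → cis-carveol.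

Step 13
Reactants: 18 allylic alcohol
Product: 19 epoxy alcohol (18 with the ring C=C epoxidized on the hydroxyl face, oxirane cis to the side chain)
Conditions: VO(acac)2 (cat.), t-BuOOH, CH2Cl2, 0 °C → rt
Reagents that add atoms: tert-butyl hydroperoxide, CC(C)(C)OO
Why: Vanadium-catalysed hydroxyl-directed epoxidation delivers oxygen syn to the allylic OH and should leave the prenyl, methylidene and ester-conjugated alkenes alone.

Step 14
Reactants: 19 epoxy alcohol
Product: 20 (1S,3S,4S,6S)-1-methyl-4-[(3R)-6-methyl-3-(3-methylbut-2-enoyloxy)hepta-1,5-dien-2-yl]-2-oxo-7-oxabicyclo[4.1.0]heptan-3-yl 3-methylbut-2-enoate (target, CNP0140369.1)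
Conditions: Dess–Martin periodinane, CH2Cl2, rt
Reagents that add atoms: none
Why: Dess–Martin oxidation of the secondary alcohol under near-neutral conditions gives the epoxy ketone without touching the oxirane or the esters.

**Compound list**

1 | acrolein | C=CC=O | starting material
2 | 2,3-dibromopropanal | O=CC(Br)CBr | intermediate (not isolated)
3 | 2-bromoacrolein | C=C(Br)C=O | intermediate
4 | (3R)-2-bromohexa-1,5-dien-3-ol | C=C(Br)[C@@H](CC=C)O | intermediate
5 | (3R)-2-bromo-6-methylhepta-1,5-dien-3-ol | C=C(Br)[C@@H](CC=C(C)C)O | intermediate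
6 | tert-butyl{[(3R)-2-bromo-6-methylhepta-1,5-dien-3-yl]oxy}dimethylsilane | C=C(Br)[C@@H](CC=C(C)C)O[Si](C)(C)C(C)(C)C | intermediate
7 | (2E)-3-(tributylstannyl)prop-2-en-1-ol | OC/C=C/[Sn](CCCC)(CCCC)CCCC | starting material
8 | (2E,5R)-5-[(tert-butyldimethylsilyl)oxy]-8-methyl-4-methylidenenona-2,7-dien-1-ol | OC/C=C/C(=C)[C@@H](CC=C(C)C)O[Si](C)(C)C(C)(C)C | intermediate
9 | [(2R,3R)-3-{(3R)-3-[(tert-butyldimethylsilyl)oxy]-6-methylhepta-1,5-dien-2-yl}oxiran-2-yl]methanol | OC[C@H]1O[C@@H]1C(=C)[C@@H](CC=C(C)C)O[Si](C)(C)C(C)(C)C | intermediate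
10 | (2S,3R)-3-{(3R)-3-[(tert-butyldimethylsilyl)oxy]-6-methylhepta-1,5-dien-2-yl}oxirane-2-carboxylic acid | OC(=O)[C@H]1O[C@@H]1C(=C)[C@@H](CC=C(C)C)O[Si](C)(C)C(C)(C)C | intermediate
11 | S-(pyridin-2-yl) (2S,3R)-3-{(3R)-3-[(tert-butyldimethylsilyl)oxy]-6-methylhepta-1,5-dien-2-yl}oxirane-2-carbothioate | O=C(Sc1ccccn1)[C@H]1O[C@@H]1C(=C)[C@@H](CC=C(C)C)O[Si](C)(C)C(C)(C)C | intermediate
12 | but-2-en-2-ylmagnesium bromide (E/Z mixture, THF solution) | CC=C(C)[Mg]Br | starting material
13 | 1-[(2S,3R)-3-{(3R)-3-[(tert-butyldimethylsilyl)oxy]-6-methylhepta-1,5-dien-2-yl}oxiran-2-yl]-2-methylbut-2-en-1-one (E/Z mixture) | CC=C(C)C(=O)[C@H]1O[C@@H]1C(=C)[C@@H](CC=C(C)C)O[Si](C)(C)C(C)(C)C | intermediate (not isolated)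
14 | potassium dienolate of 13 (oxido group cis to the methyl, oxiranyl carbon cis to the vinyl group) | C=C/C(C)=C(/[O-])[C@H]1O[C@@H]1C(=C)[C@@H](CC=C(C)C)O[Si](C)(C)C(C)(C)C.[K+] | intermediate (not isolated)
15 | (5S,6S)-5-{(3R)-3-[(tert-butyldimethylsilyl)oxy]-6-methylhepta-1,5-dien-2-yl}-6-hydroxy-2-methylcyclohex-2-en-1-one | C=C([C@@H](CC=C(C)C)O[Si](C)(C)C(C)(C)C)[C@@H]1CC=C(C)C(=O)[C@H]1O | intermediate
16 | (5S,6S)-6-hydroxy-5-[(3R)-3-hydroxy-6-methylhepta-1,5-dien-2-yl]-2-methylcyclohex-2-en-1-one | C=C([C@@H](CC=C(C)C)O)[C@@H]1CC=C(C)C(=O)[C@H]1O | intermediate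
17 | (3R)-6-methyl-2-[(1S,6S)-4-methyl-6-(3-methylbut-2-enoyloxy)-5-oxocyclohex-3-en-1-yl]hepta-1,5-dien-3-yl 3-methylbut-2-enoate | C=C([C@@H](CC=C(C)C)OC(=O)C=C(C)C)[C@@H]1CC=C(C)C(=O)[C@H]1OC(=O)C=C(C)C | intermediate
18 | allylic alcohol from 17 (ring hydroxyl cis to the side chain, trans to the adjacent acyloxy group) | C=C([C@@H](CC=C(C)C)OC(=O)C=C(C)C)[C@@H]1CC=C(C)[C@H](O)[C@H]1OC(=O)C=C(C)C | intermediate
19 | epoxy alcohol from 18 (oxirane cis to the hydroxyl and to the side chain) | C=C([C@@H](CC=C(C)C)OC(=O)C=C(C)C)[C@@H]1C[C@@H]2O[C@]2(C)[C@H](O)[C@H]1OC(=O)C=C(C)C | intermediate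
20 | (1S,3S,4S,6S)-1-methyl-4-[(3R)-6-methyl-3-(3-methylbut-2-enoyloxy)hepta-1,5-dien-2-yl]-2-oxo-7-oxabicyclo[4.1.0]heptan-3-yl 3-methylbut-2-enoate | C=C([C@@H](CC=C(C)C)OC(=O)C=C(C)C)[C@@H]1C[C@@H]2O[C@]2(C)C(=O)[C@H]1OC(=O)C=C(C)C | target

**Summary**

Total step count: 14. Longest linear sequence: 14 steps (1 → 20); 7 and 12 are purchased.

**Steps most likely to fail**

1. Step 9 (proposed new method). The dienolate may be alkylated at its α-carbon, or the oxirane may be opened by other nucleophiles in the flask (thiolate, alkoxide) before the γ-carbon reaches the allylic carbon. Fallback, from dienol 8 back to 15: oxidation with MnO2 should give the (2E)-dienal F1; addition of 12 at −78 °C gives the bis-allylic alcohol F2; a second MnO2 oxidation gives the cross-conjugated trienone F3. Treatment with KN(SiMe3)2 and warming should effect the oxy-anion-accelerated 6π-electrocyclization (vinylogous intramolecular Michael addition) of the 2-oxidohexatriene. The resulting cyclohexadienolate would be hydroxylated in the same flask with 2-(phenylsulfonyl)-3-phenyloxaziridine, anti to the new ring substituent. This should return 15 together with its (5R,6R)-diastereomer, to be separated by chromatography; the ring centres are then no longer set by the oxirane.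

2. Step 7. The free vinyl glycidic acid may suffer acid-promoted oxirane opening or decarboxylative fragmentation during oxidation or activation. Fallback, from epoxy alcohol 9 back to 15: Parikh–Doering oxidation (SO3·pyridine, DMSO, i-Pr2NEt) should give the epoxy aldehyde F4; addition of 12 at −78 °C gives the carbinol F5 (mixture at the new carbinol carbon, which does not matter); Dess–Martin oxidation gives epoxy dienone 13, now isolated, which is cyclized with KOt-Bu as in step 9. The C(=O)–C(CH3) bond is then made by addition and oxidation instead of acyl substitution, and no free acid is handled.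

3. Step 12. The neighbouring acyl group may migrate to the new hydroxyl, which would later place the ketone on the wrong carbon, or hydride delivery may show poor facial selectivity. Fallback, from 15 to 20: silylation of the ring hydroxyl (TBSOTf, 2,6-lutidine) gives the bis-silyl ether F6; Luche reduction gives the allylic alcohol F7; VO(acac)2/t-BuOOH gives the epoxy alcohol F8; Dess–Martin oxidation gives the epoxy ketone F9; HF·pyridine gives the epoxy ketone diol F10; double acylation with 3-methylbut-2-enoyl chloride, pyridine and DMAP gives 20. The esters are thus introduced only after the ring oxidation pattern is fixed.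

**Further compounds**

F1 | step 9 | (2E,5R)-5-[(tert-butyldimethylsilyl)oxy]-8-methyl-4-methylidenenona-2,7-dienal | O=C/C=C/C(=C)[C@@H](CC=C(C)C)O[Si](C)(C)C(C)(C)C
F2 | step 9 | (5E,8R)-8-[(tert-butyldimethylsilyl)oxy]-3,11-dimethyl-7-methylidenedodeca-2,5,10-trien-4-ol (mixture at C-4 and at the 2-alkene) | CC=C(C)C(O)/C=C/C(=C)[C@@H](CC=C(C)C)O[Si](C)(C)C(C)(C)C
F3 | step 9 | (5E,8R)-8-[(tert-butyldimethylsilyl)oxy]-3,11-dimethyl-7-methylidenedodeca-2,5,10-trien-4-one (E/Z at the 2-alkene) | CC=C(C)C(=O)/C=C/C(=C)[C@@H](CC=C(C)C)O[Si](C)(C)C(C)(C)C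
F4 | step 7 | (2S,3R)-3-{(3R)-3-[(tert-butyldimethylsilyl)oxy]-6-methylhepta-1,5-dien-2-yl}oxirane-2-carbaldehyde | O=C[C@H]1O[C@@H]1C(=C)[C@@H](CC=C(C)C)O[Si](C)(C)C(C)(C)C
F5 | step 7 | 1-[(2R,3R)-3-{(3R)-3-[(tert-butyldimethylsilyl)oxy]-6-methylhepta-1,5-dien-2-yl}oxiran-2-yl]-2-methylbut-2-en-1-ol (mixture at the carbinol carbon and at the alkene) | CC=C(C)C(O)[C@H]1O[C@@H]1C(=C)[C@@H](CC=C(C)C)O[Si](C)(C)C(C)(C)C
F6 | step 12 | (5S,6S)-6-[(tert-butyldimethylsilyl)oxy]-5-{(3R)-3-[(tert-butyldimethylsilyl)oxy]-6-methylhepta-1,5-dien-2-yl}-2-methylcyclohex-2-en-1-one | C=C([C@@H](CC=C(C)C)O[Si](C)(C)C(C)(C)C)[C@@H]1CC=C(C)C(=O)[C@H]1O[Si](C)(C)C(C)(C)C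
F7 | step 12 | allylic alcohol from F6 (ring hydroxyl cis to the side chain) | C=C([C@@H](CC=C(C)C)O[Si](C)(C)C(C)(C)C)[C@@H]1CC=C(C)[C@H](O)[C@H]1O[Si](C)(C)C(C)(C)C
F8 | step 12 | epoxy alcohol from F7 (oxirane cis to the hydroxyl and to the side chain) | C=C([C@@H](CC=C(C)C)O[Si](C)(C)C(C)(C)C)[C@@H]1C[C@@H]2O[C@]2(C)[C@H](O)[C@H]1O[Si](C)(C)C(C)(C)C
F9 | step 12 | bis-silyl epoxy ketone from F8 | C=C([C@@H](CC=C(C)C)O[Si](C)(C)C(C)(C)C)[C@@H]1C[C@@H]2O[C@]2(C)C(=O)[C@H]1O[Si](C)(C)C(C)(C)C
F10 | step 12 | (1S,3S,4S,6S)-3-hydroxy-4-[(3R)-3-hydroxy-6-methylhepta-1,5-dien-2-yl]-1-methyl-7-oxabicyclo[4.1.0]heptan-2-one | C=C([C@@H](CC=C(C)C)O)[C@@H]1C[C@@H]2O[C@]2(C)C(=O)[C@H]1O
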